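Amounts first: 0.30 M of Ly goes in, and Ze, once formed, can fall back to Ux or go onward by two ways, one of which consumes more Ly.

Ly 0.30 M; time 80 s

    Ly → Ux (k1 = 0.0083 s⁻¹)
    Ux ⇌ Ze (K2 = 5.4, k2 = 0.090 s⁻¹)
    Ux ⇌ Ty (K3 = 160, k3 = 0.0059 s⁻¹)
    Ze → Aj (k4 = 0.0044 s⁻¹)
    Ly + Ze → Jy (k5 = 0.040 L mol⁻¹ s⁻¹)

- amount of Ze at 80 s, in percent of the Ly charged
- amount of Jy at 80 s, in percent of the Ly charged
- amount of Ux at 80 s, in percent of the Ly charged

- percent here means Ly units held: one Jy counts as two
- run time (flask): 80 s

Ze is lost by a first-order step to Aj and by a step whose pseudo-first-order constant, the rate constant of Ly + Ze times [Ly], falls as Ly falls. Freezing [Ly] at one well-chosen value makes that a constant. Ux passes on with a half-life of 7.70 s, short against 80 s, so Ze can be taken to grow roughly in proportion to time. The loss of Ze is then weighted towards late times, with its centre at 53.3 s. There, with the Ly + Ze draw on Ly set aside, [Ly] is 0.193 M.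

A small table of the two onward exits from Ze:

- At the start: [Ly] 0.30 M; exit to Jy 0.0120 s⁻¹; exit to Aj 0.0044 s⁻¹.
- At 53.3 s: [Ly] 0.193 M; exit to Jy 0.00771 s⁻¹; exit to Aj 0.0044 s⁻¹.

The first row has the exit to Jy faster than the exit to Aj, by a factor of 2.73. The second row is the one to carry, and its exit to Jy is still the faster. Their quotient is the split 1.75, the Ze units taken by Ly for each Ze unit going to Aj over the run. One Jy holds one Ze, so the percent of Jy over twice the percent of Aj should read the split. This reckoning gives a ratio, not amounts.

The forecast, made by hand (“stepped by hand in 10 s trapezoid steps”), stands at 23% Ze, 15.4% Jy and 8.1% Ux. The simulated flask gives 22.9% Ze, 15.5% Jy and 8.11% Ux.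

In this flask, at 32.4 s, the Ly + Ze step uses Ze 2.0 times as fast as the step to Aj, and by 80 s the 15.5% of Jy against 4.60% of Aj reads 1.68 against the split of 1.75. In a neighbouring flask charged with 0.075 M of Ly, the split is 0.438, and its 4.58% of Jy against 5.26% of Aj at 80 s reads 0.435.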